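The 1,4-dioxane ring is opened at the O1–C8a aryl ether bond. In benzo ring A, C8a lies para to the C6 propenoate chain whereas C4a lies meta, so only C8a is a phenylogous acceptor carbon. A fluoride placed there is displaced by the benzylic C2 alkoxide in an intramolecular SNAr. This single operation closes the ring, decides which oxygen sits on which ring carbon, and copies the threo array of the open chain into the trans-(2R,3R) ring, because no bond at C2 or C3 is touched. The precursor is a threo 1-aryl-2-aryloxypropane-1,3-diol with its primary hydroxyl tritylated, both stereocentres coming from one Evans syn glycolate aldol.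

Key step: step 7

Remark on numbering: 2,3-dihydro-1,4-benzodioxine numbering is used, namely O1, C2 (aryl-bearing), C3 (CH2OH-bearing), O4, C4a, C5 to C8, C8a. The propenoic acid chain stands on C6, and the target is the trans-(2R,3R) isomer.

Step 1
Reactants: 1 4-fluoro-3-hydroxybenzaldehyde; 2 tert-butyl (triphenylphosphoranylidene)acetate
Product: 3 tert-butyl (E)-3-(4-fluoro-3-hydroxyphenyl)prop-2-enoate
Conditions: toluene, 80 °C
Reagents that add atoms: none
Why: Wittig olefination with a stabilised ylide, which should give the E-enoate selectively and tolerates the free phenol.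

Step 2
Reactants: 3 tert-butyl (E)-3-(4-fluoro-3-hydroxyphenyl)prop-2-enoate; 4 (S)-4-benzyl-3-(chloroacetyl)-1,3-oxazolidin-2-one
Product: 5 tert-butyl (E)-3-(3-{2-[(4S)-4-benzyl-2-oxo-1,3-oxazolidin-3-yl]-2-oxoethoxy}-4-fluorophenyl)prop-2-enoate
Conditions: K2CO3, MeCN, rt
Reagents that add atoms: none
Why: Williamson ether synthesis (SN2) of the acidic 2-fluorophenol on the strongly activated α-chloro imide, with a carbonate base too mild to open the imide or touch the auxiliary stereocentre.

Step 3
Reactants: 6 vanillin
Product: 7 3-methoxy-4-(methoxymethoxy)benzaldehyde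
Conditions: MOMCl, iPr2NEt, CH2Cl2, 0 °C to rt
Reagents that add atoms: chloromethyl methyl ether COCCl
Why: Standard O-alkylation of a phenol to its MOM acetal, a group that is stable to boron enolates, borohydride and alkoxide and is labile to acid at the end.

Step 4
Reactants: 5 aryloxyacetyl imide; 7 3-methoxy-4-(methoxymethoxy)benzaldehyde
Product: 10 tert-butyl (E)-3-[3-({(1R,2S)-3-[(4S)-4-benzyl-2-oxo-1,3-oxazolidin-3-yl]-1-hydroxy-1-[3-methoxy-4-(methoxymethoxy)phenyl]-3-oxopropan-2-yl}oxy)-4-fluorophenyl]prop-2-enoate (syn aldol; acyl chain 2S,3R), via Z-dibutylboron enolate 8 (not isolated), via dibutylboron aldolate 9 (not isolated)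
Conditions: Bu2BOTf, Et3N, CH2Cl2, −78 to 0 °C; 7, −78 to 0 °C; then pH 7 buffer, MeOH, 30% H2O2, 0 °C
Reagents that add atoms: dibutylboron triflate CCCCB(CCCC)OS(=O)(=O)C(F)(F)F (its boron group is present in 8 and 9 only and is removed in the oxidative work-up)
Why: Evans syn glycolate aldol, in which soft enolisation gives Z-enolate 8, and 8 adds to the aldehyde through a chair Zimmerman–Traxler transition state on the face away from the benzyl group of the (S)-auxiliary, so both stereocentres (2S,3R, syn) are set at once.

Step 5
Reactants: 10 syn aldol imide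
Product: 11 tert-butyl (E)-3-[4-fluoro-3-({(1R,2R)-1,3-dihydroxy-1-[3-methoxy-4-(methoxymethoxy)phenyl]propan-2-yl}oxy)phenyl]prop-2-enoate (threo diol)
Conditions: NaBH4, THF/H2O (4:1), 0 °C to rt
Reagents that add atoms: none
Why: Reductive cleavage of an N-acyl oxazolidinone by borohydride, which reduces the activated imide carbonyl but not the hindered conjugated tert-butyl ester and touches no stereocentre (the descriptor at the aryloxy carbon changes from S to R only through the CIP ranking).

Step 6
Reactants: 11 threo diol
Product: 12 tert-butyl (E)-3-[4-fluoro-3-({(1R,2R)-1-hydroxy-1-[3-methoxy-4-(methoxymethoxy)phenyl]-3-(trityloxy)propan-2-yl}oxy)phenyl]prop-2-enoate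
Conditions: TrCl, Et3N, DMAP (cat.), CH2Cl2, rt
Reagents that add atoms: trityl chloride ClC(c1ccccc1)(c1ccccc1)c1ccccc1
Why: Sterically controlled tritylation (SN1-type transfer of the trityl cation), which should take the primary hydroxyl and leave the hindered secondary benzylic one free.

Step 7
Reactants: 12 primary trityl ether with free benzylic alcohol
Product: 15 tert-butyl (E)-3-[(2R,3R)-2-[3-methoxy-4-(methoxymethoxy)phenyl]-3-(trityloxymethyl)-2,3-dihydro-1,4-benzodioxin-6-yl]prop-2-enoate, via potassium benzylic alkoxide 13 (not isolated), via Meisenheimer adduct 14 (not isolated)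
Conditions: KOtBu (1.2 equiv), THF/DMF (4:1), 0 to 50 °C
Reagents that add atoms: potassium tert-butoxide CC(C)(C)[O-].[K+] (its potassium is the counter-ion in 13 and 14 only)
Why: KOtBu deprotonates the only free hydroxyl to alkoxide 13, which adds to the fluorine-bearing carbon (the future C8a) of ring A to give Meisenheimer adduct 14, whose charge is carried through C6 into the propenoate as an extended ester enolate, and loss of fluoride rearomatises the ring to 15 (addition–elimination SNAr, in effect a phenylogous oxa-Michael addition followed by β-elimination). The closest known reaction type is the base-mediated intramolecular SNAr etherification of 2-fluoroaryl ethers and 2-fluoroarylalkanols that is used to make benzodioxanes, chromans and benzoxazines. The one ring closed is the six-membered 1,4-dioxane, formed in a formally 6-exo-trig addition at C8a if the C8a=C8 π bond is counted as the acceptor. No lasting stereocentre is created (the sp3 C8a of 14 is lost again), and because no bond at either oxygen-bearing carbon is broken the (1R,2R)-threo array set by the aldol is mapped onto the (2R,3R)-trans ring, reached through a chair-like arrangement with aryl and CH2OTr both equatorial. The step needs chemoselectivity between two hydroxyls that could each close a benzodioxane, secured by the trityl ether on the primary one, and site selectivity on ring A, secured by the single C–F bond para to the acceptor, while C4a is meta to it so that no Smiles-type aryl migration can scramble O1 and O4. tert-Butoxide matches the ester, which makes any transesterification degenerate, and intermolecular oxa-Michael addition to the enoate is reversible and drains into the irreversible loss of fluoride.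

Step 8
Reactants: 15 protected benzodioxane
Product: 16 (E)-3-[(2R,3R)-2-(4-hydroxy-3-methoxyphenyl)-3-(hydroxymethyl)-2,3-dihydro-1,4-benzodioxin-6-yl]prop-2-enoic acid (target)
Conditions: TFA/CH2Cl2 (1:2), H2O (5 vol%), 0 °C to rt; brief aq. NaHCO3/MeOH, then acidify
Reagents that add atoms: none
Why: Global acidolysis (E1 loss of isobutene from the ester, SN1 cleavage of the trityl ether, hydrolysis of the MOM acetal) frees all three groups in one operation, and any reversible ionisation of the benzylic C2–O1 bond can only re-close to the more stable trans ring because C3 stays fixed.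

Compound list
1 | 4-fluoro-3-hydroxybenzaldehyde | O=Cc1ccc(F)c(O)c1 | starting material
2 | tert-butyl (triphenylphosphoranylidene)acetate | CC(C)(C)OC(=O)C=P(c1ccccc1)(c1ccccc1)c1ccccc1 | starting material
3 | tert-butyl (E)-3-(4-fluoro-3-hydroxyphenyl)prop-2-enoate | CC(C)(C)OC(=O)/C=C/c1ccc(F)c(O)c1 | intermediate
4 | (S)-4-benzyl-3-(chloroacetyl)-1,3-oxazolidin-2-one | O=C(CCl)N1[C@@H](Cc2ccccc2)COC1=O | starting material
5 | aryloxyacetyl imide of 3 with the (S)-benzyl oxazolidinone | CC(C)(C)OC(=O)/C=C/c1ccc(F)c(OCC(=O)N2[C@@H](Cc3ccccc3)COC2=O)c1 | intermediate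
6 | vanillin | COc1cc(C=O)ccc1O | starting material
7 | 3-methoxy-4-(methoxymethoxy)benzaldehyde | COCOc1ccc(C=O)cc1OC | intermediate
8 | Z-dibutylboron enolate of 5 (not isolated) | CCCCB(CCCC)O/C(N1[C@@H](Cc2ccccc2)COC1=O)=C\Oc1cc(/C=C/C(=O)OC(C)(C)C)ccc1F | intermediate
9 | dibutylboron aldolate (not isolated) | O=C(N1[C@@H](Cc2ccccc2)COC1=O)[C@@H](Oc1cc(/C=C/C(=O)OC(C)(C)C)ccc1F)[C@H](OB(CCCC)CCCC)c1ccc(OCOC)c(OC)c1 | intermediate
10 | (2S,3R)-syn aldol imide | O=C(N1[C@@H](Cc2ccccc2)COC1=O)[C@@H](Oc1cc(/C=C/C(=O)OC(C)(C)C)ccc1F)[C@H](O)c1ccc(OCOC)c(OC)c1 | intermediate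
11 | (1R,2R)-threo 1-aryl-2-aryloxypropane-1,3-diol | OC[C@@H](Oc1cc(/C=C/C(=O)OC(C)(C)C)ccc1F)[C@H](O)c1ccc(OCOC)c(OC)c1 | intermediate
12 | primary trityl ether of 11 | C(c1ccccc1)(c1ccccc1)(c1ccccc1)OC[C@@H](Oc1cc(/C=C/C(=O)OC(C)(C)C)ccc1F)[C@H](O)c1ccc(OCOC)c(OC)c1 | intermediate
13 | potassium benzylic alkoxide of 12 (not isolated) | C(c1ccccc1)(c1ccccc1)(c1ccccc1)OC[C@@H](Oc1cc(/C=C/C(=O)OC(C)(C)C)ccc1F)[C@H]([O-])c1ccc(OCOC)c(OC)c1.[K+] | intermediate
14 | Meisenheimer adduct, drawn as the extended potassium ester enolate (not isolated) | COc1cc([C@H]2OC3(F)C=CC(=CC=C([O-])OC(C)(C)C)C=C3O[C@@H]2COC(c2ccccc2)(c2ccccc2)c2ccccc2)ccc1OCOC.[K+] | intermediate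
15 | protected (2R,3R)-trans benzodioxane tert-butyl ester | COc1cc([C@H]2Oc3ccc(/C=C/C(=O)OC(C)(C)C)cc3O[C@@H]2COC(c2ccccc2)(c2ccccc2)c2ccccc2)ccc1OCOC | intermediate
16 | (E)-3-[(2R,3R)-2-(4-hydroxy-3-methoxyphenyl)-3-(hydroxymethyl)-2,3-dihydro-1,4-benzodioxin-6-yl]prop-2-enoic acid | COc1cc([C@H]2Oc3ccc(/C=C/C(=O)O)cc3O[C@@H]2CO)ccc1O | target

Total step count: 8. Longest linear sequence: 7 (steps 1, 2, 4, 5, 6, 7, 8).

Steps most likely to fail

Step 7. The propenoate may activate the C–F carbon too weakly, so ring closure would be slow. Under forcing conditions the alkoxide could instead expel the neighbouring aryloxide (epoxide formation) or add to the enoate of a second molecule. The fallback exchanges the acceptor for a stronger one. From 12, Lemieux–Johnson cleavage of the enoate (OsO4 cat., NaIO4, 2,6-lutidine, dioxane/H2O) should give the open-chain 4-fluorobenzaldehyde F1, in which fluorine stands para to a formyl group. Cs2CO3 in DMF at 60 °C should then close the ring by the same O1–C8a bond formation to the benzodioxane-6-carbaldehyde F2. Wittig olefination of F2 with ylide 2 in toluene comes back to the route at 15.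

Step 8. Strong acid may ionise the electron-rich benzylic ether bond faster than the ring re-closes, which would lead to oligomerisation. The liberated guaiacol ring may also be alkylated by trityl or tert-butyl cations or by formaldehyde. The fallback separates the ester cleavage from the acid step. From 15, saponification with powdered KOH in THF (rt to 40 °C, then careful acidification) should give the protected cinnamic acid F3. The base cannot open this ring because the phenol is still masked. The trityl ether and the MOM acetal are then removed with dilute acid only (2 M aq. HCl/THF, 40 °C), which comes back to the route at 16.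

Step 4. Enolisation of the aryloxyacetyl imide may be incomplete, addition to the electron-rich aldehyde may be sluggish, or facial selectivity may be poor. The fallback sets both centres by a catalytic dynamic kinetic resolution.
- From 3, alkylation with ethyl bromoacetate (K2CO3, acetone) should give the ethyl aryloxyacetate F4.
- Its lithium enolate (LiHMDS, THF, −78 °C) adds to 7 to give the stereorandom β-hydroxy ester F5.
- Dess–Martin oxidation gives the configurationally labile α-aryloxy β-keto ester F6.
- Noyori-type asymmetric transfer hydrogenation with dynamic kinetic resolution (RuCl(p-cymene)[(S,S)-TsDPEN], HCO2H/Et3N 5:2, 30 °C) should funnel both enantiomers into the syn-(2S,3R) hydroxy ester F7. This reaction type is known for α-alkoxy β-keto esters, and the catalyst enantiomer is chosen by the usual aryl ketone model.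
- LiBH4 in THF at 0 °C comes back to the route at 11.

Further compounds
F1 | step 7 | 4-fluoro-3-({(1R,2R)-1-hydroxy-1-[3-methoxy-4-(methoxymethoxy)phenyl]-3-(trityloxy)propan-2-yl}oxy)benzaldehyde | C(c1ccccc1)(c1ccccc1)(c1ccccc1)OC[C@@H](Oc1cc(C=O)ccc1F)[C@H](O)c1ccc(OCOC)c(OC)c1
F2 | step 7 | (2R,3R)-2-[3-methoxy-4-(methoxymethoxy)phenyl]-3-(trityloxymethyl)-2,3-dihydro-1,4-benzodioxine-6-carbaldehyde | COc1cc([C@H]2Oc3ccc(C=O)cc3O[C@@H]2COC(c2ccccc2)(c2ccccc2)c2ccccc2)ccc1OCOC
F3 | step 8 | (E)-3-[(2R,3R)-2-[3-methoxy-4-(methoxymethoxy)phenyl]-3-(trityloxymethyl)-2,3-dihydro-1,4-benzodioxin-6-yl]prop-2-enoic acid | COc1cc([C@H]2Oc3ccc(/C=C/C(=O)O)cc3O[C@@H]2COC(c2ccccc2)(c2ccccc2)c2ccccc2)ccc1OCOC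
F4 | step 4 | tert-butyl (E)-3-[3-(2-ethoxy-2-oxoethoxy)-4-fluorophenyl]prop-2-enoate | CCOC(=O)COc1cc(/C=C/C(=O)OC(C)(C)C)ccc1F
F5 | step 4 | ethyl 2-aryloxy-3-hydroxy-3-[3-methoxy-4-(methoxymethoxy)phenyl]propanoate, mixture of stereoisomers | CCOC(=O)C(Oc1cc(/C=C/C(=O)OC(C)(C)C)ccc1F)C(O)c1ccc(OCOC)c(OC)c1
F6 | step 4 | ethyl 2-aryloxy-3-[3-methoxy-4-(methoxymethoxy)phenyl]-3-oxopropanoate, racemic and configurationally labile | CCOC(=O)C(Oc1cc(/C=C/C(=O)OC(C)(C)C)ccc1F)C(=O)c1ccc(OCOC)c(OC)c1
F7 | step 4 | ethyl (2S,3R)-2-aryloxy-3-hydroxy-3-[3-methoxy-4-(methoxymethoxy)phenyl]propanoate (syn) | CCOC(=O)[C@@H](Oc1cc(/C=C/C(=O)OC(C)(C)C)ccc1F)[C@H](O)c1ccc(OCOC)c(OC)c1
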